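**Plan**

- Retrosynthetic cuts, in order: the C7–propenyl bond (Suzuki coupling); the bond between C2 of the dioxane ring and the hydroxydimethoxyphenyl ring (Friedel–Crafts attack on a C2 oxocarbenium ion); C2–OAc back to the lactone C2=O; the lactone O1–C2 bond and the aryl C8a–O1 bond (Baeyer–Villiger oxidation of an aldehyde); the O4–C3 ether bond (Mitsunobu reaction).
- Forward: 5-bromo-o-vanillin is etherified with ethyl (S)-lactate; Baeyer–Villiger oxidation turns CHO into the second ring oxygen and lactonisation closes the 1,4-dioxane ring; reductive acetylation gives the lactol acetate; the aryl ring is then joined at C2 as free 2,6-dimethoxyphenol; the (E)-propenyl group is put on last.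
- Enabling feature: with the aryl group removed, C2 of the dioxane ring is an acetal-level carbon on ring oxygen O1 (a masked aldehyde that opens to an oxocarbenium ion). The aryl carbon that bonds to it is para to the free OH of a 2,6-dimethoxyphenol whose two ortho positions carry OMe, so both partners react by their innate polarity, without protection or prefunctionalisation of the arene.
- Stereochemistry: C3 (R) comes from ethyl (S)-lactate by Mitsunobu inversion. C2 (R) is set in the key step trans to the C3 methyl group; the product is a p-hydroxybenzyl aryl ether and can converge on the trans isomer by reversible C2–O1 ionisation. The E alkene comes from the boronate.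
- Helpers: the bromine on ring A holds the place of the acid-sensitive propenyl group and deactivates ring A in the key step; the acetate is the activating group and leaves in the key step.

Key step: step 4

Assumption: 8 is used as its mixture of C2 epimers, since C2 becomes planar in step 4.

**Step 1**
Reactants: 1 5-bromo-2-hydroxy-3-methoxybenzaldehyde; 2 ethyl (S)-lactate
Product: 3 ethyl (2R)-2-(4-bromo-2-formyl-6-methoxyphenoxy)propanoate
Conditions: PPh3, DIAD, THF, 0 °C → rt
Reagents that add atoms: none
Why: Mitsunobu reaction: the acidic phenol of 1 (flanked by CHO and OMe) displaces the activated secondary hydroxyl of 2 in an SN2 process, so the (S) centre is inverted to the (R) aryloxy centre that becomes C3, and placing this ether oxygen next to the OMe-bearing carbon fixes the regiochemistry of ring A.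

**Step 2**
Reactants: 3 ethyl (2R)-2-(4-bromo-2-formyl-6-methoxyphenoxy)propanoate
Product: 6 (3R)-7-bromo-5-methoxy-3-methyl-2,3-dihydro-1,4-benzodioxin-2-one, via aryl formate 4 (not isolated), via hydroxy ester 5 (not isolated)
Conditions: mCPBA, CH2Cl2, 0 °C → rt; then TsOH·H2O (cat.), EtOH, rt; then toluene, reflux (EtOH distilled off)
Reagents that add atoms: meta-chloroperoxybenzoic acid, OOC(=O)c1cccc(Cl)c1
Why: Baeyer–Villiger (Dakin-type) oxidation in which the electron-rich 2-alkoxyaryl group migrates to give the aryl formate, acid-catalysed ethanolysis frees the phenol, and six-membered lactonisation onto the neighbouring ester is driven by removal of ethanol, under acidic conditions that should leave the α-aryloxy stereocentre untouched.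

**Step 3**
Reactants: 6 (3R)-7-bromo-5-methoxy-3-methyl-2,3-dihydro-1,4-benzodioxin-2-one
Product: 8 (3R)-7-bromo-5-methoxy-3-methyl-2,3-dihydro-1,4-benzodioxin-2-yl acetate (C2 epimers), via aluminium lactolate 7 (not isolated)
Conditions: DIBAL-H, CH2Cl2, −78 °C; then pyridine, DMAP, Ac2O, −78 → 0 °C
Reagents that add atoms: acetic anhydride, CC(=O)OC(C)=O
Why: Reductive acetylation of a lactone (Rychnovsky protocol), in which DIBAL-H stops at the tetrahedral aluminium lactolate at −78 °C and acylation in the same flask traps it as the α-acetoxy ether, a defined oxocarbenium precursor.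

**Step 4**
Reactants: 8 (3R)-7-bromo-5-methoxy-3-methyl-2,3-dihydro-1,4-benzodioxin-2-yl acetate; 9 2,6-dimethoxyphenol
Product: 11 4-[(2R,3R)-7-bromo-5-methoxy-3-methyl-2,3-dihydro-1,4-benzodioxin-2-yl]-2,6-dimethoxyphenol, via oxocarbenium ion 10 (not isolated)
Conditions: 9 (1.2 equiv), TMSOTf (0.2 equiv), 4 Å MS, CH2Cl2, −40 → 0 °C
Reagents that add atoms: none
Why: The acid ionises the acetate at C2 to the cyclic oxocarbenium ion 10 (C2=O1+), which is attacked by C4 of 9, the only position activated by the free OH because both ortho positions carry OMe; rearomatisation gives 11 and regenerates the acid, and any O-aryl acetal formed first at the hindered phenol oxygen is reversible and should funnel to the C-adduct. The closest known reaction type is the Lewis-acid Friedel–Crafts C-arylation of lactol acetates by phenols, as in aryl C-glycoside synthesis. No ring is closed in the C–C bond formation because the dioxane ring is already in place; if the C2–O1 bond ionises afterwards, reclosure of the tethered phenol onto the p-quinone methide is 6-exo-trig. The new C2 stereocentre is controlled by the lactate-derived C3 centre: the aryl group should end trans to the methyl group (both pseudo-equatorial on the half-chair), because the p-hydroxybenzyl aryl ether of 11 can equilibrate at C2 under the acid through that reversible C2–O1 ionisation, whichever face is attacked first, and C3 is not touched. The step needs para C-arylation over O-arylation, mono- over bis-arylation, and attack by 9 rather than by ring A of a second molecule of 8; these are secured by the blocked ortho positions of 9, by a small excess of 9 at low temperature with only catalytic acid, and by the bromine and acetal substituents that deactivate ring A.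

**Step 5**
Reactants: 11 4-[(2R,3R)-7-bromo-5-methoxy-3-methyl-2,3-dihydro-1,4-benzodioxin-2-yl]-2,6-dimethoxyphenol; 12 (E)-prop-1-enylboronic acid pinacol ester
Product: 13 2,6-dimethoxy-4-[(2R,3R)-5-methoxy-3-methyl-7-[(1E)-prop-1-en-1-yl]-2,3-dihydro-1,4-benzodioxin-2-yl]phenol
Conditions: Pd(dppf)Cl2 (5 mol %), K2CO3, 1,4-dioxane/H2O, 80 °C, degassed
Reagents that add atoms: none
Why: Suzuki–Miyaura coupling, in which oxidative addition into the aryl bromide, transmetalation of the alkenylboronate and reductive elimination proceed with retention of the E geometry, the free phenol is tolerated as its phenoxide, and the two stereocentres are not involved.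

**Compound list**

1 | 5-bromo-2-hydroxy-3-methoxybenzaldehyde | O=Cc1cc(Br)cc(OC)c1O | starting material
2 | ethyl (S)-lactate | C[C@H](O)C(=O)OCC | starting material
3 | ethyl (2R)-2-(4-bromo-2-formyl-6-methoxyphenoxy)propanoate | C[C@@H](Oc1c(C=O)cc(Br)cc1OC)C(=O)OCC | intermediate
4 | ethyl (2R)-2-[4-bromo-2-(formyloxy)-6-methoxyphenoxy]propanoate | C[C@@H](Oc1c(OC=O)cc(Br)cc1OC)C(=O)OCC | intermediate
5 | ethyl (2R)-2-(4-bromo-2-hydroxy-6-methoxyphenoxy)propanoate | C[C@@H](Oc1c(O)cc(Br)cc1OC)C(=O)OCC | intermediate
6 | (3R)-7-bromo-5-methoxy-3-methyl-2,3-dihydro-1,4-benzodioxin-2-one | O=C1Oc2cc(Br)cc(OC)c2O[C@@H]1C | intermediate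
7 | diisobutylaluminium (3R)-7-bromo-5-methoxy-3-methyl-2,3-dihydro-1,4-benzodioxin-2-olate | CC(C)C[Al](CC(C)C)OC1Oc2cc(Br)cc(OC)c2O[C@@H]1C | intermediate
8 | (3R)-7-bromo-5-methoxy-3-methyl-2,3-dihydro-1,4-benzodioxin-2-yl acetate (C2 epimers) | CC(=O)OC1Oc2cc(Br)cc(OC)c2O[C@@H]1C | intermediate
9 | 2,6-dimethoxyphenol | COc1cccc(OC)c1O | starting material
10 | (3R)-7-bromo-5-methoxy-3-methyl-3H-1,4-benzodioxin-1-ium (C2 oxocarbenium ion) | C1=[O+]c2cc(Br)cc(OC)c2O[C@@H]1C | intermediate
11 | 4-[(2R,3R)-7-bromo-5-methoxy-3-methyl-2,3-dihydro-1,4-benzodioxin-2-yl]-2,6-dimethoxyphenol | Brc1cc(OC)c2c(c1)O[C@H](c1cc(OC)c(O)c(OC)c1)[C@@H](C)O2 | intermediate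
12 | (E)-prop-1-enylboronic acid pinacol ester | C/C=C/B1OC(C)(C)C(C)(C)O1 | starting material
13 | 2,6-dimethoxy-4-[(2R,3R)-5-methoxy-3-methyl-7-[(1E)-prop-1-en-1-yl]-2,3-dihydro-1,4-benzodioxin-2-yl]phenol | C/C=C/c1cc(OC)c2c(c1)O[C@H](c1cc(OC)c(O)c(OC)c1)[C@@H](C)O2 | target

**Totals**

Total step count: 5. Longest linear sequence: 5 steps (1 → 3 → 6 → 8 → 11 → 13).

**Steps most likely to fail**

Step 4. Three processes may intervene. The oxocarbenium ion may lose the C3 proton to the achiral 1,4-benzodioxine, or undergo a hydride shift, which would erode the C3 configuration. The ring-opened benzylic cation of the product may be arylated a second time. Convergence on the trans isomer may be incomplete.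

Step 3. The aluminium lactolate may collapse by loss of the aryloxide before acylation, so that acetylation lands on the phenol oxygen of the ring-opened aldehyde or reduction runs on. The fallback sets out from 6 and comes back at 11. Lactone 6 would be reduced with DIBAL-H and quenched cold with Rochelle salt, so that the ring-closed lactol (3R)-7-bromo-5-methoxy-3-methyl-2,3-dihydro-1,4-benzodioxin-2-ol F1 is isolated. F1 would be condensed directly with 9 under catalytic Sc(OTf)3 or TfOH with 4 Å molecular sieves in CH2Cl2, a dehydrative Friedel–Crafts arylation of a free lactol that bypasses 8.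

Step 5. Under aqueous base the phenoxide may open the benzylic C2–O1 ether to a quinone methide that is trapped by water, and oxidative addition into the electron-rich aryl bromide may be slow. The fallback sets out from 11 and comes back at 13. A Stille coupling with allyltributylstannane under neutral conditions (Pd(PPh3)4, toluene, 100 °C) would give 2,6-dimethoxy-4-[(2R,3R)-5-methoxy-3-methyl-7-(prop-2-en-1-yl)-2,3-dihydro-1,4-benzodioxin-2-yl]phenol F2. Ruthenium hydride isomerisation of the allyl group into conjugation (RuHCl(CO)(PPh3)3, toluene, 80 °C) should then give 13 as the thermodynamically favoured E alkene.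

**Further compounds**

F1 | step 3 | (3R)-7-bromo-5-methoxy-3-methyl-2,3-dihydro-1,4-benzodioxin-2-ol (C2 epimers) | OC1Oc2cc(Br)cc(OC)c2O[C@@H]1C
F2 | step 5 | 2,6-dimethoxy-4-[(2R,3R)-5-methoxy-3-methyl-7-(prop-2-en-1-yl)-2,3-dihydro-1,4-benzodioxin-2-yl]phenol | C=CCc1cc(OC)c2c(c1)O[C@H](c1cc(OC)c(O)c(OC)c1)[C@@H](C)O2
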